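(Readings and results are calculated on assumed constants, and the scatter is random.)

the same everywhere: starting material 0.039 M; protic impurity 0.0195 M; free catalyst 0.21 mM; stray impurity 63 µM

|  | second substrate | remark | time |
|---|---|---|---|
| west | 0.055 M | run made earlier |  |
| east | 0.086 M | run made earlier |  |
| flask | 0.0390 M |  | 5.0 d |

- west (time / d: starting material / %, catalyst intermediate A / %, target / %): 0.417: 52, 2, 40; 1.25: 8, 0, 77; 2.00: 0, 0, 81; 3.00: 0, 0, 84; 5.00: 2, 1, 85; 6.00: 2, 1, 84
- east (time / d: starting material / %, catalyst intermediate A / %, target / %): 0.500: 48, 0, 42; 0.833: 26, 0, 61; 1.25: 10, 1, 73; 2.00: 0, 0, 82; 4.00: 1, 0, 85; 6.00: 0, 0, 83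

(each reading ± 1.5 percentage points)

- the species in which most of what was charged as starting material, at 5.0 d sits (starting material / catalyst intermediate A / target)
- the largest share itself, whichever of these holds it, in percent of the starting material charged



East holds 1.56 times the second substrate of west, yet at 1.25 d starting material reads 10% in east and 8% in west. The two runs give one ladder of times.

On the lowest rung stands catalyst intermediate A. The catalyst charge equals 0.538% of the starting material charge, and the intermediate reads no higher than 2%. Next, starting material in the two runs reaches half near 0.458 d. At 2.00 d it reads 0% in west and 0% in east. From 3.00 d on, target lies flat within the scatter.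

The asked time lies 10.9 of those half-times out. But the flask's 0.0390 M of second substrate stands below both runs, so this step is an extrapolation. My own reckoning replaces the curve of target by one mean, the yield on conversion, or selectivity:

yield on conversion = c(target) / (charged c(starting material) − c(starting material))

mean of the five target readings from 3.00 d on = 84.2%

At those readings starting material reads at most 2%, so the denominator is taken as the whole charge.

The error shows on the curve. East at 1.25 d gives 75.8% by this mean against 73% read, a miss of 2.8 percentage points. So I expect target in the flask at 84.2%.

The forecast names the same species at a lower share: target at about 80%, “with the range skewed low”.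

The flask gives target at 85.3%.

    starting material + free catalyst ⇌ catalyst intermediate A (K = 74.0 L mol⁻¹, k = 1.20 L mol⁻¹ s⁻¹)
    catalyst intermediate A → free catalyst + target (k = 0.00470 s⁻¹)
    second substrate + free catalyst ⇌ catalyst intermediate B (K = 14.0 L mol⁻¹, k = 0.0480 L mol⁻¹ s⁻¹)
    catalyst intermediate B → free catalyst + second product (k = 0.00440 s⁻¹)
    starting material + protic impurity → quenched substrate (k = 1.90 × 10⁻⁴ L mol⁻¹ s⁻¹)
    free catalyst + stray impurity → spent catalyst (k = 2.40 L mol⁻¹ s⁻¹)

The forecast stood 5.3 points below the flask. At the asked time the flask holds 0% starting material and 25.7% of its second substrate. The same mean serves a reading of this recipe at 30 h, earlier than the asked time. There 8.10% of the starting material remains, so the yield on conversion gives 77.4% target. That neighbouring flask holds 77.8%.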